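Ring B is built, not functionalised: it is cut at C3–C4 and C1–C2 (C1 = aryloxy carbon, C3 = carbon bearing the quaternary side chain, C5/C6 = catechol carbons). A Stille coupling joins racemic 4-chloro-2,3-dimethoxycyclobutenone to an (S)-1-(trimethylstannyl)vinyl compound that already carries the quaternary stereocentre. 4π opening and 6π closure of the resulting dienylketene then deliver the ring B phenol in the same flask. The step exploits the 5-alkylpyrogallol pattern of ring B with one distinct terminal oxygen: the cyclobutenone carbonyl becomes the only free hydroxyl at C1, ready for Ullmann union with the (R)-ring A bromide before global demethylation.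

Key step: step 8

Assumption: Lig is the sulfonate-bearing imidazolinium salt trans-1-(2,6-diisopropylphenyl)-4,5-diphenyl-3-(2-sulfonatophenyl)-4,5-dihydroimidazolium; the ligand enantiomer is chosen in each case to give the (S) enyne in step 2 and the (R) arene in step 9, to be confirmed by a test run.

Step 1
Reactants: 1 (2E,6E)-farnesol
Product: 2 diethyl [(2E,6E)-3,7,11-trimethyldodeca-2,6,10-trien-1-yl] phosphate
Conditions: ClP(O)(OEt)2, Et3N, DMAP (cat.), CH2Cl2, 0 °C → rt
Reagents that add atoms: diethyl chlorophosphate, CCOP(=O)(Cl)OCC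
Why: Phosphorylation of a primary allylic alcohol at phosphorus under amine base is routine and leaves the E alkenes untouched.

Step 2
Reactants: 3 trimethylsilylacetylene; 2 diethyl (2E,6E)-farnesyl phosphate
Product: 5 trimethyl[(3S,6E)-3-ethenyl-3,7,11-trimethyldodeca-6,10-dien-1-yn-1-yl]silane, via alkynylalane 4 (not isolated)
Conditions: i-Bu2AlH, Et3N (5 mol%), hexanes, 0 → 22 °C; then 2, CuCl2·2H2O (5 mol%), the appropriate Lig enantiomer premetalated with Ag2O (2.5 mol%), THF, −15 °C
Reagents that add atoms: none
Why: In this copper-catalysed enantioselective allylic substitution the alkynyl group of alane 4 should add SN2′ at C3 of the (E)-allylic phosphate, and the catalyst formed from CuCl2·2H2O and the chiral sulfonate carbene ligand selects one face of the trisubstituted alkene and so sets the (S) quaternary centre.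

Step 3
Reactants: 5 trimethyl[(3S,6E)-3-ethenyl-3,7,11-trimethyldodeca-6,10-dien-1-yn-1-yl]silane
Product: 6 (3S,6E)-3-ethenyl-3,7,11-trimethyldodeca-6,10-dien-1-yne
Conditions: K2CO3 (cat.), MeOH, rt
Reagents that add atoms: none
Why: Protodesilylation by methanolysis of the alkynyl C–Si bond is selective and cannot affect the hydrogen-free quaternary centre.

Step 4
Reactants: 6 (3S,6E)-3-ethenyl-3,7,11-trimethyldodeca-6,10-dien-1-yne
Product: 8 (3S,6E)-2-bromo-3-ethenyl-3,7,11-trimethyldodeca-1,6,10-triene, via bromoalkenylborane 7 (not isolated)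
Conditions: B-bromo-9-borabicyclo[3.3.1]nonane, CH2Cl2, 0 °C → rt; then AcOH, 0 °C
Reagents that add atoms: B-bromo-9-borabicyclo[3.3.1]nonane, BrB1C2CCCC1CCC2
Why: Haloboration adds B–Br syn across the terminal alkyne only, with the bulky boron at the terminal carbon and bromine at the internal one, so sterics and electronics agree (a hydrostannation would have to place tin next to the quaternary carbon), and protonolysis of the C–B bond leaves the 2-bromo-1-alkene.

Step 5
Reactants: 8 (3S,6E)-2-bromo-3-ethenyl-3,7,11-trimethyldodeca-1,6,10-triene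
Product: 10 trimethyl[(3S,6E)-3-ethenyl-3,7,11-trimethyldodeca-1,6,10-trien-2-yl]stannane, via alkenyllithium 9 (not isolated)
Conditions: t-BuLi (2.1 equiv), Et2O, −78 °C; then Me3SnCl, −78 °C → rt
Reagents that add atoms: chlorotrimethylstannane, C[Sn](C)(C)Cl
Why: Bromine–lithium exchange followed by stannylation fixes the metal regiospecifically at the 1-substituted vinyl carbon, and trimethyltin is chosen over tributyltin because it transmetalates faster at a hindered carbon.

Step 6
Reactants: 11 dimethyl squarate
Product: 12 4-hydroxy-2,3-dimethoxycyclobut-2-en-1-one (racemic)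
Conditions: LiAlH(OtBu)3 (1.05 equiv), THF, −78 → −20 °C; pH 7 work-up
Reagents that add atoms: none
Why: This hydride 1,2-reduction with a bulky, mild reagent should stop after one carbonyl because the remaining one is a deactivated vinylogous ester, and the new carbinol centre is racemic and is erased in step 8.

Step 7
Reactants: 12 4-hydroxy-2,3-dimethoxycyclobut-2-en-1-one
Product: 13 4-chloro-2,3-dimethoxycyclobut-2-en-1-one (racemic)
Conditions: PPh3, hexachloroacetone, CH2Cl2, −20 → 0 °C; used at once without chromatography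
Reagents that add atoms: hexachloroacetone, ClC(Cl)(Cl)C(=O)C(Cl)(Cl)Cl
Why: Appel-type chlorination displaces the allylic, α-keto hydroxyl through its oxyphosphonium salt under neutral, cold conditions, which avoids the acid-triggered loss of methanol typical of such hydroxycyclobutenones.

Step 8
Reactants: 13 4-chloro-2,3-dimethoxycyclobut-2-en-1-one; 10 trimethyl[(3S,6E)-3-ethenyl-3,7,11-trimethyldodeca-1,6,10-trien-2-yl]stannane
Product: 17 2,3-dimethoxy-5-[(3S,6E)-3,7,11-trimethyldodeca-1,6,10-trien-3-yl]phenol, via alkenylcyclobutenone 14 (not isolated), via dienylketene 15 (not isolated), via cyclohexadienone 16 (not isolated)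
Conditions: 13 (1.3 equiv), PdCl2(PhCN)2 (5 mol%), tri(2-furyl)phosphine (10 mol%), CuI (10 mol%), dioxane, 50 °C; then 100 °C
Reagents that add atoms: none
Why: Zerovalent palladium, generated from PdCl2(PhCN)2 by the stannane, inserts into the allylic, α-keto C–Cl bond of 13, the alkenyl group of 10 is transferred from tin (relayed by CuI, which eases transmetalation at the hindered 1-(tert-alkyl)vinyl carbon) and reductive elimination forms the C3–C4 bond of ring B in 14. Warming then opens 14 by conrotatory 4π ring opening to dienylketene 15, and ring B is closed by thermal disrotatory 6π electrocyclisation, which forms C1–C2 and gives dienone 16 that tautomerises to phenol 17. The closest known reaction type is the palladium-catalysed coupling of 4-chlorocyclobutenones with alkenylstannanes followed by thermal benzannulation to phenols. No stereocentre is created: the chlorine-bearing carbon is racemic and becomes planar on ring opening, and the (S) quaternary centre carries no hydrogen and passes through unchanged. The step needs regiocontrol, which the connectivity secures, because the ketene carbon can only become C1 with the single free hydroxyl, the two methoxy carbons C6 and C5, the former CHCl carbon C4 and the vinyl CH2 C2, and because ring opening is reversible so that both ketene geometries drain through the one that can cyclise. It also needs chemoselectivity over the three spectator alkenes, secured by the far higher reactivity of the activated C–Cl bond toward zerovalent palladium and by 6π closure being faster than any ketene–alkene cycloaddition.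

Step 9
Reactants: 18 2-bromo-4-iodo-1-methoxybenzene; 2 diethyl (2E,6E)-farnesyl phosphate
Product: 21 2-bromo-1-methoxy-4-[(3R,6E)-3,7,11-trimethyldodeca-1,6,10-trien-3-yl]benzene, via aryllithium 19 (not isolated), via arylalane 20 (not isolated)
Conditions: n-BuLi (1.0 equiv), THF, −78 °C; Et2AlCl, −78 → 0 °C; then 2, CuCl2·2H2O (5 mol%), the appropriate Lig enantiomer premetalated with Ag2O (2.5 mol%), THF, −30 °C
Reagents that add atoms: none
Why: Selective iodine–lithium exchange and transmetalation give arylalane 20, whose aryl group should add SN2′ at C3 of the (E)-phosphate in a copper-catalysed enantioselective allylic substitution, where the chiral ligand selects the opposite alkene face to that in step 2 and sets the (R) quaternary centre while the bromine is carried along as the coupling handle.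

Step 10
Reactants: 21 2-bromo-1-methoxy-4-[(3R,6E)-3,7,11-trimethyldodeca-1,6,10-trien-3-yl]benzene; 17 2,3-dimethoxy-5-[(3S,6E)-3,7,11-trimethyldodeca-1,6,10-trien-3-yl]phenol
Product: 22 1,2-dimethoxy-3-{2-methoxy-5-[(3R,6E)-3,7,11-trimethyldodeca-1,6,10-trien-3-yl]phenoxy}-5-[(3S,6E)-3,7,11-trimethyldodeca-1,6,10-trien-3-yl]benzene
Conditions: 17 (1.2 equiv), CuI (10 mol%), N,N-dimethylglycine (30 mol%), Cs2CO3, dioxane, 100 °C
Reagents that add atoms: none
Why: In this Ullmann ether synthesis the caesium phenoxide of 17 should displace bromide from 21 under CuI and amino acid catalysis, conditions that accept ortho-alkoxy groups on both partners and leave isolated alkenes and both quaternary centres alone.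

Step 11
Reactants: 22 1,2-dimethoxy-3-{2-methoxy-5-[(3R,6E)-3,7,11-trimethyldodeca-1,6,10-trien-3-yl]phenoxy}-5-[(3S,6E)-3,7,11-trimethyldodeca-1,6,10-trien-3-yl]benzene
Product: 23 3-{2-hydroxy-5-[(3R,6E)-3,7,11-trimethyldodeca-1,6,10-trien-3-yl]phenoxy}-5-[(3S,6E)-3,7,11-trimethyldodeca-1,6,10-trien-3-yl]benzene-1,2-diol (target)
Conditions: Me3SiSNa (excess), 1,3-dimethyl-2-imidazolidinone, 185 °C, sealed tube, argon; dilute aq. HCl
Reagents that add atoms: none
Why: Nucleophilic SN2 demethylation by the thiolate should cleave all three aryl methyl ethers under base-only conditions that spare the acid-sensitive polyene, and because each freed phenoxide is silylated by the reagent the second methoxy group of the ring B catechol is not shielded by a neighbouring negative charge before aqueous acid releases the hydroxyls.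

Compound list
1 | (2E,6E)-farnesol | CC(C)=CCC/C(C)=C/CC/C(C)=C/CO | starting material
2 | diethyl [(2E,6E)-3,7,11-trimethyldodeca-2,6,10-trien-1-yl] phosphate | CC(C)=CCC/C(C)=C/CC/C(C)=C/COP(=O)(OCC)OCC | intermediate
3 | trimethylsilylacetylene | C#C[Si](C)(C)C | starting material
4 | diisobutyl[(trimethylsilyl)ethynyl]alumane | CC(C)C[Al](CC(C)C)C#C[Si](C)(C)C | intermediate
5 | trimethyl[(3S,6E)-3-ethenyl-3,7,11-trimethyldodeca-6,10-dien-1-yn-1-yl]silane | C[Si](C)(C)C#C[C@](C)(C=C)CC/C=C(\C)CCC=C(C)C | intermediate
6 | (3S,6E)-3-ethenyl-3,7,11-trimethyldodeca-6,10-dien-1-yne | C#C[C@](C)(C=C)CC/C=C(\C)CCC=C(C)C | intermediate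
7 | 9-[(1Z,3S,6E)-2-bromo-3-ethenyl-3,7,11-trimethyldodeca-1,6,10-trien-1-yl]-9-borabicyclo[3.3.1]nonane | Br/C(=C\B1C2CCCC1CCC2)[C@](C)(C=C)CC/C=C(\C)CCC=C(C)C | intermediate
8 | (3S,6E)-2-bromo-3-ethenyl-3,7,11-trimethyldodeca-1,6,10-triene | C=C(Br)[C@](C)(C=C)CC/C=C(\C)CCC=C(C)C | intermediate
9 | [(3S,6E)-3-ethenyl-3,7,11-trimethyldodeca-1,6,10-trien-2-yl]lithium | [Li]C(=C)[C@](C)(C=C)CC/C=C(\C)CCC=C(C)C | intermediate
10 | trimethyl[(3S,6E)-3-ethenyl-3,7,11-trimethyldodeca-1,6,10-trien-2-yl]stannane | C=C([Sn](C)(C)C)[C@](C)(C=C)CC/C=C(\C)CCC=C(C)C | intermediate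
11 | dimethyl squarate (3,4-dimethoxycyclobut-3-ene-1,2-dione) | COC1=C(OC)C(=O)C1=O | starting material
12 | 4-hydroxy-2,3-dimethoxycyclobut-2-en-1-one (racemic) | COC1=C(OC)C(O)C1=O | intermediate
13 | 4-chloro-2,3-dimethoxycyclobut-2-en-1-one (racemic) | COC1=C(OC)C(Cl)C1=O | intermediate
14 | 2,3-dimethoxy-4-[(3S,6E)-3-ethenyl-3,7,11-trimethyldodeca-1,6,10-trien-2-yl]cyclobut-2-en-1-one (both epimers at the ring carbon) | COC1=C(OC)C(C(=C)[C@](C)(C=C)CC/C=C(\C)CCC=C(C)C)C1=O | intermediate
15 | (3E)-2,3-dimethoxy-5-[(3S,6E)-3,7,11-trimethyldodeca-1,6,10-trien-3-yl]hexa-1,3,5-trien-1-one (ketene carbon and C5 cis across C3=C4) | O=C=C(OC)/C(OC)=C\C(=C)[C@](C)(C=C)CC/C=C(\C)CCC=C(C)C | intermediate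
16 | 2,3-dimethoxy-5-[(3S,6E)-3,7,11-trimethyldodeca-1,6,10-trien-3-yl]cyclohexa-2,4-dien-1-one | COC1=C(OC)C(=O)CC([C@](C)(C=C)CC/C=C(\C)CCC=C(C)C)=C1 | intermediate
17 | 2,3-dimethoxy-5-[(3S,6E)-3,7,11-trimethyldodeca-1,6,10-trien-3-yl]phenol | COc1cc([C@](C)(C=C)CC/C=C(\C)CCC=C(C)C)cc(O)c1OC | intermediate
18 | 2-bromo-4-iodo-1-methoxybenzene | COc1ccc(I)cc1Br | starting material
19 | (3-bromo-4-methoxyphenyl)lithium | COc1ccc([Li])cc1Br | intermediate
20 | (3-bromo-4-methoxyphenyl)diethylalumane | CC[Al](CC)c1ccc(OC)c(Br)c1 | intermediate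
21 | 2-bromo-1-methoxy-4-[(3R,6E)-3,7,11-trimethyldodeca-1,6,10-trien-3-yl]benzene | COc1ccc([C@@](C)(C=C)CC/C=C(\C)CCC=C(C)C)cc1Br | intermediate
22 | 1,2-dimethoxy-3-{2-methoxy-5-[(3R,6E)-3,7,11-trimethyldodeca-1,6,10-trien-3-yl]phenoxy}-5-[(3S,6E)-3,7,11-trimethyldodeca-1,6,10-trien-3-yl]benzene | COc1ccc([C@@](C)(C=C)CC/C=C(\C)CCC=C(C)C)cc1Oc1cc([C@](C)(C=C)CC/C=C(\C)CCC=C(C)C)cc(OC)c1OC | intermediate
23 | 3-{2-hydroxy-5-[(3R,6E)-3,7,11-trimethyldodeca-1,6,10-trien-3-yl]phenoxy}-5-[(3S,6E)-3,7,11-trimethyldodeca-1,6,10-trien-3-yl]benzene-1,2-diol | C=C[C@@](C)(CC/C=C(\C)CCC=C(C)C)c1ccc(O)c(Oc2cc([C@](C)(C=C)CC/C=C(\C)CCC=C(C)C)cc(O)c2O)c1 | target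

Total steps: 11. Longest linear sequence: 8 steps (steps 1, 2, 3, 4, 5, 8, 10, 11); steps 6–7 and step 9 are side branches.

Steps most likely to fail

Step 8. Transmetalation at the hindered 1-(tert-alkyl)vinyl carbon may be too slow, so that methyl transfer from tin, or thermal and demethylative breakdown of the chlorocyclobutenone, overtakes the coupling. The fallback sets out from 2 and returns at 17: ring B is taken from an existing arene and its quaternary centre is made by the same allylic arylation as in step 9. Baeyer–Villiger oxidation of commercial 5-bromo-2,3-dimethoxybenzaldehyde (mCPBA, CH2Cl2) should give 5-bromo-2,3-dimethoxyphenyl formate F1, methanolysis (K2CO3, MeOH) 5-bromo-2,3-dimethoxyphenol F2, and MOMCl with i-Pr2NEt 5-bromo-1,2-dimethoxy-3-(methoxymethoxy)benzene F3. Bromine–lithium exchange (n-BuLi, THF, −78 °C) gives [3,4-dimethoxy-5-(methoxymethoxy)phenyl]lithium F4, Et2AlCl turns it into diethyl[3,4-dimethoxy-5-(methoxymethoxy)phenyl]alumane F5, and SN2′ arylation of 2 with CuCl2·2H2O and Lig (in the enantiomer that leads to the 3S series) premetalated with Ag2O should give 1,2-dimethoxy-3-(methoxymethoxy)-5-[(3S,6E)-3,7,11-trimethyldodeca-1,6,10-trien-3-yl]benzene F6. Catalytic HCl in MeOH at rt removes the acetal and gives 17.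

Step 7. Ionisation at the activated carbinol or chloride carbon, followed by loss of a methyl group from the neighbouring enol ether, would destroy the cyclobutenone during chlorination or handling. The fallback sets out from 12 and returns at 17: the hydroxyl is acetylated instead (Ac2O, pyridine, 0 °C) to 2,3-dimethoxy-4-oxocyclobut-2-en-1-yl acetate F7, an allylic ester that can be stored. Zerovalent palladium (Pd2(dba)3, tri(2-furyl)phosphine, LiCl, DMF, 50 °C) ionises it and couples the oxo-allyl complex with stannane 10 in an allylic acetate Stille coupling, and heating to 100 °C carries the product through 14, 15 and 16 to 17.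

Step 11. Cleavage may stall at the last methyl ether of the ring B catechol, or the long heating may degrade the polyene. The fallback sets out from 22 and returns at 23 and makes no new compound (F0): demethylation in a MeMgI melt (neat, 160–170 °C, short time, then cold aq. NH4Cl). Here magnesium binds the ether oxygen and iodide removes the methyl group, a Lewis-acid-assisted mechanism that a neighbouring aryloxide helps by chelation instead of retarding.

Further compounds
F1 | step 8 | 5-bromo-2,3-dimethoxyphenyl formate | O=COc1cc(Br)cc(OC)c1OC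
F2 | step 8 | 5-bromo-2,3-dimethoxyphenol | Oc1cc(Br)cc(OC)c1OC
F3 | step 8 | 5-bromo-1,2-dimethoxy-3-(methoxymethoxy)benzene | COCOc1cc(Br)cc(OC)c1OC
F4 | step 8 | [3,4-dimethoxy-5-(methoxymethoxy)phenyl]lithium | [Li]c1cc(OC)c(OC)c(OCOC)c1
F5 | step 8 | diethyl[3,4-dimethoxy-5-(methoxymethoxy)phenyl]alumane | CC[Al](CC)c1cc(OC)c(OC)c(OCOC)c1
F6 | step 8 | 1,2-dimethoxy-3-(methoxymethoxy)-5-[(3S,6E)-3,7,11-trimethyldodeca-1,6,10-trien-3-yl]benzene | COCOc1cc([C@](C)(C=C)CC/C=C(\C)CCC=C(C)C)cc(OC)c1OC
F7 | step 7 | 2,3-dimethoxy-4-oxocyclobut-2-en-1-yl acetate | CC(=O)OC1C(OC)=C(OC)C1=O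
F0 | step 11 | none | none
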